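## The problem

The target is the C2-arm O-sulfate of (+)-isolariciresinol, an all-trans 1-aryltetralin. In the tetralin numbering used throughout, C1 (S) carries the 4-hydroxy-3-methoxyphenyl group, C2 (R) the CH2OSO3H arm, C3 (R) the CH2OH arm, C4 is a benzylic methylene, and ring A (C4a–C8a) bears OMe on C6 and OH on C7. Ring B must be annulated onto an electron-rich arene through two bonds, C1–C8a and C4–C4a, to adjacent carbons of ring A. The all-trans array is the all-equatorial, thermodynamic one. C1 is doubly benzylic and C3 becomes epimerisable whenever C4 is a carbonyl, so one secured centre, C2, can dictate the other two, and only one absolute stereochemical event is needed. Two pairs of near-identical groups must be told apart: the two primary hydroxymethyl arms (one sulfated, one free) and the two ring-A oxygens (one methylated, one free). The alkyl sulfate monoester tolerates neither strong acid nor hot nucleophiles and makes every later intermediate a salt, so it must come almost last and be unveiled under neutral conditions. Free phenols would be sulfated too, and the electron-rich rings and the C1–H bond exclude late oxidants. The enabling feature is that ring A is attached through adjacent C8a and C4a to C1 and C4, the two ends of the C1–C2–C3–C4 chain. If these ends are bonded to each other in a four-membered ketone (C4 the carbonyl, C1 the aryl-bearing α-carbon), an aryne can be inserted into that bond. The C4 carbonyl left behind then marks C7 (para) against C6 and C3 (α) against C2.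

## Retrosynthesis

**25 ⇐ 23 ⇐ 21 (benzyl–oxygen and S–O bonds).** The last operation cuts the three benzyl–oxygen bonds of sodium sulfate 23 (both phenols and the C3 arm) by hydrogenolysis, followed by protonation to 25. Before that, the S–O bond is formed on alcohol 21, whose C2 hydroxymethyl group is the only free hydroxyl. Any endgame needing acid or strong base next to the sulfate is thereby avoided. The forward steps must meet exactly one hydroxyl in the sulfation and leave the sulfate salt untouched in the hydrogenolysis.

**21 ⇐ 20 ⇐ 19 ⇐ 18 (C2-arm silyl ether, C4 oxygen).** The C2 arm of 21 is traced to the silyl ether 20, and the C4 methylene of 20 to alcohol 19 and ketone 18. The carbonyl is placed at C4 rather than removed earlier because it is needed twice more going backwards (α-activation of C3, para-activation of C7). Its removal is asked to pass through a C4 cation stabilised by the C7 oxygen and to leave C3 alone.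

**18 ⇐ 16 (C3–CH2 bond).** The C3 arm is cut off at the bond between C3 and its CH2, so that it enters late as a benzyloxymethyl electrophile on enolate 17. The neighbouring plan would carry both arms through the ring expansion as identical ethers. It would leave the arms indistinguishable (a reduction, acetal, deprotection and deoxygenation detour of about five steps). It would also expose a β-alkoxy ketone to the basic aryne step and to hot thiolate, where β-elimination threatens. Here C3 is the only enolisable position of 16, the arms are born different (silyl on C2, benzyl on C3), and the fixed C2 centre directs the newcomer trans.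

**16 ⇐ 15 ⇐ 14 (ring-A oxygens).** The C7 benzyl ether of 16 comes from bisphenol 15, and 15 from dimethyl ether 14 by cleaving the C7–OCH3 bond. Only this ether is para to the C4 ketone, so nucleophilic dealkylation by a thiolate finds it. The aryl benzyl ether of the pendant ring cannot survive that reagent, so it is allowed to fall and both phenols of 15 are benzylated together. A thiolate-proof acetal on the pendant phenol would need acid next to the sulfate or an extra exchange step.

**14 ⇐ 9 + 10 (C1–C8a and C4–C4a, the key cut).** Both bonds from ring B to ring A are cut at once, giving cyclobutanone 9 and the symmetrical ortho-silylaryl triflate 10, the source of aryne 12. Against Friedel–Crafts or cyclisation cuts this makes ring A a purchased reagent and removes any question of ring-closure regiochemistry on the arene. The precursor shrinks to a four-membered ring with one stereocentre that matters. The forward reaction must enolise 9 at the aryl-bearing carbon (enolate 11), arylate it on carbon, close the aryl anion onto the carbonyl (alkoxide 13) and fragment the shared bond.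

**9 ⇐ 6 + 2 (cyclobutane bonds C1–C2 and C3–C4).** The four-membered ring is cut into keteniminium 7, made from amide 6, and allyl silyl ether 2. The terminal alkene fixes the regiochemistry (arm on the carbon next to the aryl-bearing one), and the C2-symmetric auxiliary of 6 is asked to set the single decisive stereocentre; hydrolysis of iminium salt 8 returns the auxiliary. Amide 6 comes from acid 3 and amine 4 through acid chloride 5, and ether 2 from alcohol 1.

## Roads not taken

**Alternative 1:** The cut runs through ring A itself: C4a–C8a, C5–C6 and C7–C8. Rings A and B would arise together when the open-chain 1,7-diyne A2, which already holds C1, C2 and C3 with differently protected arms, is cyclotrimerised with the alkynyl boronate A3 under Cp*RuCl(cod) to give arene A1. Protodesilylation at C5 and oxidation of the C7–B bond would then give exactly the C6-OMe/C7-OH pattern.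
- Merits: ring-A oxygens and both arms are distinct by construction, and no late dealkylation is needed.
- Weak points: all three stereocentres must be built on an acyclic chain with no thermodynamic help (A2 is estimated at ten or more steps). A3 must orient so that its methoxy carbon bonds to the silylated, most crowded alkyne terminus. A3 is an electron-rich ynol ether of doubtful stability. A 1,7-diyne closes its carbocycle more slowly than it oligomerises with itself.
- Comparison: this road is better than the chosen one in the ring-A oxygen problem (the chosen plan spends steps 5 and 6 on it) and equal in arm differentiation. The chosen plan sets one stereocentre by external control and lets C1 and C3 follow, and it reaches its ring-closure precursor 9 in three steps.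

**Alternative 2:** The cut is the C2–C3 bond. The open-chain diester A5 (only C1 stereogenic; tert-butyl ester on the C2 side, methyl ester on the C3 side) would be doubly deprotonated and oxidised with CuCl2, joining the two ester α-carbons to give the trans-diester A4.
- Merits: the reaction class is known, the C7 benzyl ether and C6 methyl ether are fixed from the start, and C1 is accessible by catalytic asymmetric conjugate arylation. The two esters differ, so the arms can be told apart, and both new centres are α to esters and can be equilibrated to trans.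
- Weak points: an oxidant meets two trioxygenated arenes and a doubly benzylic C1–H. Six-membered closure of a dienolate competes with intermolecular coupling. Selective reduction of one ester, protection, reduction of the other, sulfation and deprotection make the endgame as long as the chosen one.
- Comparison: this road is ahead in precedent for its key step and in ring-A differentiation. The chosen plan sets against it a ring closure driven by the release of two four-membered rings, no oxidant, and a much shorter approach to the closure precursor.

**Alternative 3:** The cut is C1–C2. The bis-aryl carbinol aldehyde A7 would be ionised by acid to the pendant-ring para-quinone methide A8, and the enamine of the tethered aldehyde (secondary amine catalyst) would add to its exocyclic carbon to give the formyl tetralin A6.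
- Merits: amine-catalysed 1,6-additions to para-quinone methides formed in situ are established. The free pendant phenol is the activating group rather than a burden. The C2 arm is born as an aldehyde, so arms and ring-A oxygens are distinct from the outset. C3 controls C2 (epimerisable) and C1 through a chair-like closure. The endgame is short: phenol protection, reduction, sulfation and hydrogenolysis.
- Weak points: A7 needs an ortho-disubstituted arene carrying an enantiopure β-branched aldehyde chain and an acid-labile benzhydrol (estimated at about eight steps). The cationic intermediate can be captured by ring A of a second molecule. C1 is set kinetically.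
- Comparison: this is the strongest rival. It is better than the chosen plan in precedent, in endgame length (four steps after the key step against eight) and in having every oxygen distinct from the start. The chosen plan sets against it a three-step access to 9 from bought materials, ring A purchased whole as 10, and a C1 centre that base can correct.

Key step: step 4

Assumption 1: the auxiliary is taken to shield one face, chosen by the amine enantiomer; both enantiomers are commercial, and the one leading to the (3S) cyclobutanone 9 is used.

Assumption 2: the target is drawn as the free hydrogen sulfate, so the sodium salt 24 is protonated cold with one equivalent of acid; the salt is the form to store.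

## Steps

Step 1
Reactants: 1 prop-2-en-1-ol
Product: 2 triisopropyl(prop-2-en-1-yloxy)silane
Conditions: iPr3SiCl, imidazole, DMF, 0 °C → rt
Reagents that add atoms: chlorotriisopropylsilane, CC(C)[Si](Cl)(C(C)C)C(C)C
Why: Standard silylation of a primary alcohol; the bulky triisopropylsilyl ether is chosen to survive fluoride at room temperature (step 4), hot thiolate (step 5) and brief acid (step 9) and to be orthogonal to benzyl.

Step 2
Reactants: 3 [4-(benzyloxy)-3-methoxyphenyl]acetic acid; 4 trans-2,5-dimethylpyrrolidine (the enantiomer that delivers (2S,3S)-9 in step 3)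
Product: 6 2-[4-(benzyloxy)-3-methoxyphenyl]-1-(trans-2,5-dimethylpyrrolidin-1-yl)ethan-1-one, via acid chloride 5 (not isolated)
Conditions: (COCl)2, cat. DMF, CH2Cl2, 0 °C → rt; then 4, Et3N, CH2Cl2, 0 °C → rt
Reagents that add atoms: none
Why: Acid chloride formation followed by amide formation; the acid chloride overcomes the low nucleophilicity of the α,α'-disubstituted pyrrolidine.

Step 3
Reactants: 6 the amide from step 2; 2 triisopropyl(prop-2-en-1-yloxy)silane
Product: 9 (2S,3S)-2-[4-(benzyloxy)-3-methoxyphenyl]-3-{[(triisopropylsilyl)oxy]methyl}cyclobutan-1-one, via keteniminium triflate 7 (not isolated), via cyclobutaniminium triflate 8 (not isolated)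
Conditions: Tf2O, 2,4,6-collidine, 2 (3 equiv), ClCH2CH2Cl, −20 → 80 °C; then sat. aq. NaHCO3, rt
Reagents that add atoms: water, O
Why: Keteniminium (2+2) cycloaddition: amide activation gives 7, the CH2 terminus of the alkene bonds to the electrophilic central carbon so the arm ends on C3, and hydrolysis of 8 gives the ketone and returns the auxiliary. The C2-symmetric pyrrolidine differentiates the two faces of approach and sets C3 (S); the aryl-bearing C2 settles trans during the basic work-up and is erased in step 4 in any case.

Step 4
Reactants: 9 the cyclobutanone from step 3; 10 4,5-dimethoxy-2-(trimethylsilyl)phenyl trifluoromethanesulfonate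
Product: 14 (1S,2S)-1-[4-(benzyloxy)-3-methoxyphenyl]-6,7-dimethoxy-4-oxo-2-{[(triisopropylsilyl)oxy]methyl}-1,2,3,4-tetrahydronaphthalene, via potassium enolate 11 (not isolated), via 4,5-dimethoxybenzyne 12 (not isolated), via fused benzocyclobutenoxide 13 (not isolated)
Conditions: KN(SiMe3)2 (0.95 equiv), THF, −78 → 0 °C; then 10 (1.2 equiv), KF, 18-crown-6, THF, 0 °C → rt; sat. aq. NH4Cl
Reagents that add atoms: none
Why: Proposed new method: the conjugated enolate 11 should add through carbon to aryne 12 (released from 10 by fluoride), forming C1–C8a; the ortho aryl anion then adds to the strained carbonyl (C4–C4a) to give alkoxide 13, whose shared C1–C4 bond fragments, and protonation at C1 gives 14. The closest known reaction types are aryne insertion into the C–C bond of cyclic β-keto esters and of α-aryl ketones, and the opening of ketone-enolate/aryne benzocyclobutenols to ring-expanded aryl ketones; a cyclobutanone has not served as the enolate partner. Ring B is therefore closed by two-carbon ring expansion (4-exo-trig carbonyl addition, then C–C fragmentation of the alkoxide, four- to six-membered), not by a direct six-membered cyclisation, and the driving force is the loss of both four-membered rings together with formation of a diaryl-stabilised, ketone-conjugated anion. The only new stereocentre, C1, is set by protonation and can also equilibrate, since C1–H is doubly benzylic and ortho-lateral to the ketone, so the fixed C2 centre gives the 1,2-trans product; the aryl-bearing stereocentre of 9 disappears on enolisation. The step needs enolisation at the aryl-bearing α-carbon and not at the α-methylene, which conjugation with the arene secures under equilibrating conditions (slight deficit of base), and C- rather than O-arylation, which the soft aryne favours. The aryne is symmetrical, so its orientation is irrelevant. Closure of the aryl anion must outrun its protonation, which the aprotic medium and the electrophilic four-ring carbonyl favour.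

Step 5
Reactants: 14 the tetralone from step 4
Product: 15 (1S,2S)-7-hydroxy-1-(4-hydroxy-3-methoxyphenyl)-6-methoxy-4-oxo-2-{[(triisopropylsilyl)oxy]methyl}-1,2,3,4-tetrahydronaphthalene
Conditions: NaSEt (6 equiv), DMF, 110 °C; then 1 M HCl, 0 °C
Reagents that add atoms: none
Why: Nucleophilic (SN2) ether cleavage by thiolate: the C7 methyl ether is the only one whose aryloxide leaving group is stabilised by the para carbonyl, and the aryl benzyl ether falls because benzyl is the better SN2 electrophile. The C6 and pendant methoxy groups then sit ortho to a phenoxide and are deactivated; the alkyl silyl ether is not a substrate.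

Step 6
Reactants: 15 the bisphenol from step 5
Product: 16 (1S,2S)-7-(benzyloxy)-1-[4-(benzyloxy)-3-methoxyphenyl]-6-methoxy-4-oxo-2-{[(triisopropylsilyl)oxy]methyl}-1,2,3,4-tetrahydronaphthalene
Conditions: BnBr, K2CO3, DMF, rt
Reagents that add atoms: benzyl bromide, BrCc1ccccc1
Why: Williamson ether synthesis; carbonate deprotonates only the two phenols, so the ketone α-position is not alkylated, and any material that kept its pendant benzyl group in step 5 converges on the same product.

Step 7
Reactants: 16 the bis(benzyl ether) from step 6
Product: 18 (1S,2R,3R)-7-(benzyloxy)-1-[4-(benzyloxy)-3-methoxyphenyl]-3-[(benzyloxy)methyl]-6-methoxy-4-oxo-2-{[(triisopropylsilyl)oxy]methyl}-1,2,3,4-tetrahydronaphthalene, via lithium enolate 17 (not isolated)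
Conditions: LiN(SiMe3)2, THF, −78 °C; then BnOCH2Cl, −78 → −30 °C
Reagents that add atoms: benzyl chloromethyl ether, ClCOCc1ccccc1
Why: Alkylation of a lithium ketone enolate with a chloromethyl ether; C3 is the only α-position with protons, and the electrophile enters anti to the neighbouring C2 arm, giving the 2,3-trans product, which is also the thermodynamic epimer.

Step 8
Reactants: 18 the ketone from step 7
Product: 19 (1S,2R,3R,4R)-7-(benzyloxy)-1-[4-(benzyloxy)-3-methoxyphenyl]-3-[(benzyloxy)methyl]-6-methoxy-2-{[(triisopropylsilyl)oxy]methyl}-1,2,3,4-tetrahydronaphthalen-4-ol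
Conditions: NaBH4, MeOH/THF, 0 °C
Reagents that add atoms: none
Why: Borohydride reduction of an aryl ketone; hydride is expected to give mainly the 4R epimer (drawn), but the C4 configuration is of no consequence because C4 is deoxygenated in step 9 and both epimers are carried on.

Step 9
Reactants: 19 the benzylic alcohol from step 8
Product: 20 (1S,2R,3R)-7-(benzyloxy)-1-[4-(benzyloxy)-3-methoxyphenyl]-3-[(benzyloxy)methyl]-6-methoxy-2-{[(triisopropylsilyl)oxy]methyl}-1,2,3,4-tetrahydronaphthalene
Conditions: Et3SiH (5 equiv), CF3CO2H (5 equiv), CH2Cl2, −20 → 0 °C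
Reagents that add atoms: none
Why: Ionic hydrogenation: acid ionises the benzylic alcohol to a cation stabilised by the para C7 oxygen, which the silane reduces; low temperature and excess silane disfavour elimination towards C3, so the three stereocentres are kept and the benzyl and silyl ethers survive the short exposure.

Step 10
Reactants: 20 the silyl ether from step 9
Product: 21 [(1S,2R,3R)-7-(benzyloxy)-1-[4-(benzyloxy)-3-methoxyphenyl]-3-[(benzyloxy)methyl]-6-methoxy-1,2,3,4-tetrahydronaphthalen-2-yl]methanol
Conditions: Bu4NF, THF, 0 °C → rt
Reagents that add atoms: none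
Why: Fluoride cleavage of the silyl ether; benzyl ethers are inert, so only the C2 arm is set free.

Step 11
Reactants: 21 the alcohol from step 10
Product: 23 sodium [(1S,2R,3R)-7-(benzyloxy)-1-[4-(benzyloxy)-3-methoxyphenyl]-3-[(benzyloxy)methyl]-6-methoxy-1,2,3,4-tetrahydronaphthalen-2-yl]methyl sulfate, via pyridinium sulfate 22 (not isolated)
Conditions: SO3·pyridine, pyridine, rt; then aq. NaHCO3
Reagents that add atoms: sulfur trioxide–pyridine complex, [O-]S(=O)(=O)[n+]1ccccc1; sodium hydrogen carbonate, [Na+].OC([O-])=O
Why: O-Sulfation of the only free hydroxyl with the sulfur trioxide–pyridine complex, followed by cation exchange to the stable sodium salt.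

Step 12
Reactants: 23 the sodium sulfate from step 11
Product: 25 [(1S,2R,3R)-7-hydroxy-1-(4-hydroxy-3-methoxyphenyl)-3-(hydroxymethyl)-6-methoxy-1,2,3,4-tetrahydronaphthalen-2-yl]methyl hydrogen sulfate, via sodium salt 24 (not isolated)
Conditions: H2 (1 atm), Pd(OH)2/C, MeOH, rt; then 0.1 M HCl (1.0 equiv), 0 °C, C18 desalting
Reagents that add atoms: none
Why: Hydrogenolysis of the three benzyl ethers under neutral conditions, which alkyl sulfate salts tolerate; one equivalent of cold acid then gives the hydrogen sulfate as drawn without touching a stereocentre.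

## Compound list

1 | prop-2-en-1-ol | C=CCO | starting material
2 | triisopropyl(prop-2-en-1-yloxy)silane | C=CCO[Si](C(C)C)(C(C)C)C(C)C | intermediate
3 | [4-(benzyloxy)-3-methoxyphenyl]acetic acid | COc1cc(CC(=O)O)ccc1OCc1ccccc1 | starting material
4 | trans-2,5-dimethylpyrrolidine (one enantiomer; auxiliary drawn without its configuration here and in 6–8) | CC1CCC(C)N1 | starting material
5 | [4-(benzyloxy)-3-methoxyphenyl]acetyl chloride | COc1cc(CC(=O)Cl)ccc1OCc1ccccc1 | intermediate (not isolated)
6 | 2-[4-(benzyloxy)-3-methoxyphenyl]-1-(trans-2,5-dimethylpyrrolidin-1-yl)ethan-1-one | COc1cc(CC(=O)N2C(C)CCC2C)ccc1OCc1ccccc1 | intermediate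
7 | 1-{2-[4-(benzyloxy)-3-methoxyphenyl]ethenylidene}-trans-2,5-dimethylpyrrolidin-1-ium triflate (keteniminium salt) | COc1cc(C=C=[N+]2C(C)CCC2C)ccc1OCc1ccccc1.[O-]S(=O)(=O)C(F)(F)F | intermediate (not isolated)
8 | 1-[(2S,3S)-2-[4-(benzyloxy)-3-methoxyphenyl]-3-{[(triisopropylsilyl)oxy]methyl}cyclobutylidene]-trans-2,5-dimethylpyrrolidin-1-ium triflate | COc1cc([C@H]2C(=[N+]3C(C)CCC3C)C[C@@H]2CO[Si](C(C)C)(C(C)C)C(C)C)ccc1OCc1ccccc1.[O-]S(=O)(=O)C(F)(F)F | intermediate (not isolated)
9 | (2S,3S)-2-[4-(benzyloxy)-3-methoxyphenyl]-3-{[(triisopropylsilyl)oxy]methyl}cyclobutan-1-one (2,3-trans) | COc1cc([C@H]2C(=O)C[C@@H]2CO[Si](C(C)C)(C(C)C)C(C)C)ccc1OCc1ccccc1 | intermediate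
10 | 4,5-dimethoxy-2-(trimethylsilyl)phenyl trifluoromethanesulfonate | COc1cc(OS(=O)(=O)C(F)(F)F)c([Si](C)(C)C)cc1OC | starting material
11 | potassium (3S)-2-[4-(benzyloxy)-3-methoxyphenyl]-3-{[(triisopropylsilyl)oxy]methyl}cyclobut-1-en-1-olate | COc1cc(C2=C([O-])C[C@@H]2CO[Si](C(C)C)(C(C)C)C(C)C)ccc1OCc1ccccc1.[K+] | intermediate (not isolated)
12 | 4,5-dimethoxybenzyne (1,2-didehydro-4,5-dimethoxybenzene) | COC1=CC#CC=C1OC | intermediate (not isolated)
13 | potassium alkoxide of the benzocyclobutenol cis-fused to the cyclobutane through the future C1–C4 bond (pendant aryl on the fusion carbon C1 and cis to the C2 arm, O− on C4) | [O-][C@]12C[C@H](CO[Si](C(C)C)(C(C)C)C(C)C)[C@@]1(c1ccc(OCc3ccccc3)c(OC)c1)c1cc(OC)c(OC)cc12.[K+] | intermediate (not isolated)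
14 | (1S,2S)-1-[4-(benzyloxy)-3-methoxyphenyl]-6,7-dimethoxy-4-oxo-2-{[(triisopropylsilyl)oxy]methyl}-1,2,3,4-tetrahydronaphthalene (1,2-trans) | COc1cc([C@H]2c3cc(OC)c(OC)cc3C(=O)C[C@@H]2CO[Si](C(C)C)(C(C)C)C(C)C)ccc1OCc1ccccc1 | intermediate
15 | (1S,2S)-7-hydroxy-1-(4-hydroxy-3-methoxyphenyl)-6-methoxy-4-oxo-2-{[(triisopropylsilyl)oxy]methyl}-1,2,3,4-tetrahydronaphthalene | COc1cc([C@H]2c3cc(O)c(OC)cc3C(=O)C[C@@H]2CO[Si](C(C)C)(C(C)C)C(C)C)ccc1O | intermediate
16 | (1S,2S)-7-(benzyloxy)-1-[4-(benzyloxy)-3-methoxyphenyl]-6-methoxy-4-oxo-2-{[(triisopropylsilyl)oxy]methyl}-1,2,3,4-tetrahydronaphthalene | COc1cc([C@H]2c3cc(OCc4ccccc4)c(OC)cc3C(=O)C[C@@H]2CO[Si](C(C)C)(C(C)C)C(C)C)ccc1OCc1ccccc1 | intermediate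
17 | lithium C3–C4 enolate of 16 | COc1cc([C@H]2c3cc(OCc4ccccc4)c(OC)cc3C([O-])=C[C@@H]2CO[Si](C(C)C)(C(C)C)C(C)C)ccc1OCc1ccccc1.[Li+] | intermediate (not isolated)
18 | (1S,2R,3R)-7-(benzyloxy)-1-[4-(benzyloxy)-3-methoxyphenyl]-3-[(benzyloxy)methyl]-6-methoxy-4-oxo-2-{[(triisopropylsilyl)oxy]methyl}-1,2,3,4-tetrahydronaphthalene (all-trans) | COc1cc([C@H]2c3cc(OCc4ccccc4)c(OC)cc3C(=O)[C@@H](COCc3ccccc3)[C@@H]2CO[Si](C(C)C)(C(C)C)C(C)C)ccc1OCc1ccccc1 | intermediate
19 | (1S,2R,3R,4R)-7-(benzyloxy)-1-[4-(benzyloxy)-3-methoxyphenyl]-3-[(benzyloxy)methyl]-6-methoxy-2-{[(triisopropylsilyl)oxy]methyl}-1,2,3,4-tetrahydronaphthalen-4-ol (expected major C4 epimer) | COc1cc([C@H]2c3cc(OCc4ccccc4)c(OC)cc3[C@H](O)[C@@H](COCc3ccccc3)[C@@H]2CO[Si](C(C)C)(C(C)C)C(C)C)ccc1OCc1ccccc1 | intermediate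
20 | (1S,2R,3R)-7-(benzyloxy)-1-[4-(benzyloxy)-3-methoxyphenyl]-3-[(benzyloxy)methyl]-6-methoxy-2-{[(triisopropylsilyl)oxy]methyl}-1,2,3,4-tetrahydronaphthalene | COc1cc([C@H]2c3cc(OCc4ccccc4)c(OC)cc3C[C@@H](COCc3ccccc3)[C@@H]2CO[Si](C(C)C)(C(C)C)C(C)C)ccc1OCc1ccccc1 | intermediate
21 | [(1S,2R,3R)-7-(benzyloxy)-1-[4-(benzyloxy)-3-methoxyphenyl]-3-[(benzyloxy)methyl]-6-methoxy-1,2,3,4-tetrahydronaphthalen-2-yl]methanol | COc1cc([C@H]2c3cc(OCc4ccccc4)c(OC)cc3C[C@@H](COCc3ccccc3)[C@@H]2CO)ccc1OCc1ccccc1 | intermediate
22 | pyridinium [(1S,2R,3R)-7-(benzyloxy)-1-[4-(benzyloxy)-3-methoxyphenyl]-3-[(benzyloxy)methyl]-6-methoxy-1,2,3,4-tetrahydronaphthalen-2-yl]methyl sulfate | COc1cc([C@H]2c3cc(OCc4ccccc4)c(OC)cc3C[C@@H](COCc3ccccc3)[C@@H]2COS(=O)(=O)[O-])ccc1OCc1ccccc1.c1cc[nH+]cc1 | intermediate (not isolated)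
23 | sodium [(1S,2R,3R)-7-(benzyloxy)-1-[4-(benzyloxy)-3-methoxyphenyl]-3-[(benzyloxy)methyl]-6-methoxy-1,2,3,4-tetrahydronaphthalen-2-yl]methyl sulfate | COc1cc([C@H]2c3cc(OCc4ccccc4)c(OC)cc3C[C@@H](COCc3ccccc3)[C@@H]2COS(=O)(=O)[O-])ccc1OCc1ccccc1.[Na+] | intermediate
24 | sodium [(1S,2R,3R)-7-hydroxy-1-(4-hydroxy-3-methoxyphenyl)-3-(hydroxymethyl)-6-methoxy-1,2,3,4-tetrahydronaphthalen-2-yl]methyl sulfate | COc1cc([C@H]2c3cc(O)c(OC)cc3C[C@@H](CO)[C@@H]2COS(=O)(=O)[O-])ccc1O.[Na+] | intermediate (not isolated)
25 | [(1S,2R,3R)-7-hydroxy-1-(4-hydroxy-3-methoxyphenyl)-3-(hydroxymethyl)-6-methoxy-1,2,3,4-tetrahydronaphthalen-2-yl]methyl hydrogen sulfate | COc1cc([C@H]2c3cc(O)c(OC)cc3C[C@@H](CO)[C@@H]2COS(=O)(=O)O)ccc1O | target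

## Step count and least certain steps

Total step count: 12. Longest linear sequence: 11 steps (3 to 25 through steps 2–12; the branch from 1 joins at step 3).

**Step 4 (key step, proposed new method).** The most likely failure is protonation of the ortho aryl anion before it closes onto the carbonyl, which gives plain α-arylation and a dead end because the α-carbon is then quaternary. The amine N–H in the medium and any slowness of the four-ring closure would cause this. A second failure is enolisation on the methylene side, leading to insertion into the other C–C bond. Fallback by known chemistry, setting out from 9 and coming back at 14: 9 is treated with (3,4-dimethoxyphenyl)magnesium bromide in the presence of CeCl3, which suppresses enolisation, to give the tertiary 1-arylcyclobutanol F1. Oxidative ring expansion of this 1-arylcyclobutanol (cat. AgNO3, K2S2O8, CH2Cl2/H2O) proceeds by alkoxy radical formation, β-scission towards the benzylic carbon, and closure onto the ketone-bearing ring at the position para to its methoxy group. This is a known route from 1-arylcyclobutanols to 1-tetralones and would give 14, making the same two bonds with ring A brought in as a nucleophile.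

**Step 3.** The most likely failure is insufficient facial discrimination by the auxiliary towards a small terminal alkene, or a slow cycloaddition because the allylic oxygen lowers the nucleophilicity of the alkene and the keteniminium decays first. Fallback, setting out from 3 and coming back at 9: 3 is converted via its acid chloride 5 and dimethylamine into the N,N-dimethylamide F2. Under the conditions of step 3 this gives, through the less hindered keteniminium triflate F3 and the racemic cyclobutaniminium triflate F4, the racemic cyclobutanone. Preparative chromatography on a chiral stationary phase separates it into 9 and its enantiomer F5. Stereocontrol is thus replaced by resolution.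

**Step 5.** The most likely failure is loss of chemoselectivity under hot thiolate: cleavage of the silyl ether or of a further methyl ether, or condensation of the enolisable ketone. Fallback, setting out from 9 and coming back at 16 (steps 5 and 6 are then not needed):
- Commercial 4-(benzyloxy)-3-methoxyphenol is brominated ortho to the hydroxyl (NBS) to the bromophenol F6 and O-silylated (HN(SiMe3)2) to the aryl silyl ether F7.
- Bromine–lithium exchange with retro-Brook rearrangement (n-BuLi) gives the silylphenol F8, and triflation (Tf2O, pyridine) gives the unsymmetrical ortho-silylaryl triflate F9.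
- Under the conditions of step 4, enolate 11 and the unsymmetrical aryne F10 released from F9 should give 16 together with its regioisomer F11 (C6 benzyloxy, C7 methoxy). No useful regiocontrol is expected, and the two are separated by chromatography.
The ring-A oxygens are thus differentiated before ring B is made, at the price of the regioisomer.

**Step 7.** The most likely failure is O-alkylation of the enolate by the hard chloromethyl ether, or incomplete diastereoselection at C3. Fallback, setting out from 16 and coming back at 18: 16 is converted (Me3SiOTf, Et3N) into the trimethylsilyl enol ether F12. Hydroxymethylation with aqueous formaldehyde catalysed by Yb(OTf)3 (Mukaiyama aldol reaction) gives the β-hydroxy ketone F13, whose C3 centre can be equilibrated to trans. Benzylation with benzyl 2,2,2-trichloroacetimidate and catalytic TfOH then gives 18 without a basic step.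

**Step 9.** The most likely failure is elimination of the C4 cation towards C3 followed by re-protonation, which would erode the C3 configuration, or acid-induced loss of a benzyl ether. Fallback, setting out from 18 and coming back at 20 (step 8 is then not needed): 18 is condensed with tosylhydrazine (EtOH, cat. AcOH) to the tosylhydrazone F14. Reduction with catecholborane followed by NaOAc·3H2O (hydride addition to C=N, then loss of sulfinate and nitrogen) gives the methylene compound 20 without a cation at C4.

## Further compounds

F1 | step 4 | (1S,2S,3S)-2-[4-(benzyloxy)-3-methoxyphenyl]-1-(3,4-dimethoxyphenyl)-3-{[(triisopropylsilyl)oxy]methyl}cyclobutan-1-ol (new aryl trans to the C2 aryl; carbinol configuration of no consequence) | COc1cc([C@H]2[C@](O)(c3ccc(OC)c(OC)c3)C[C@@H]2CO[Si](C(C)C)(C(C)C)C(C)C)ccc1OCc1ccccc1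
F2 | step 3 | 2-[4-(benzyloxy)-3-methoxyphenyl]-N,N-dimethylacetamide | COc1cc(CC(=O)N(C)C)ccc1OCc1ccccc1
F3 | step 3 | N-{2-[4-(benzyloxy)-3-methoxyphenyl]ethenylidene}-N-methylmethanaminium triflate | COc1cc(C=C=[N+](C)C)ccc1OCc1ccccc1.[O-]S(=O)(=O)C(F)(F)F
F4 | step 3 | racemic trans N-[2-[4-(benzyloxy)-3-methoxyphenyl]-3-{[(triisopropylsilyl)oxy]methyl}cyclobutylidene]-N-methylmethanaminium triflate (one enantiomer drawn) | COc1cc([C@H]2C(=[N+](C)C)C[C@@H]2CO[Si](C(C)C)(C(C)C)C(C)C)ccc1OCc1ccccc1.[O-]S(=O)(=O)C(F)(F)F
F5 | step 3 | (2R,3R)-2-[4-(benzyloxy)-3-methoxyphenyl]-3-{[(triisopropylsilyl)oxy]methyl}cyclobutan-1-one (enantiomer of 9) | COc1cc([C@@H]2C(=O)C[C@H]2CO[Si](C(C)C)(C(C)C)C(C)C)ccc1OCc1ccccc1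
F6 | step 5 | 4-(benzyloxy)-2-bromo-5-methoxyphenol | Oc1cc(OC)c(OCc2ccccc2)cc1Br
F7 | step 5 | [4-(benzyloxy)-2-bromo-5-methoxyphenoxy]trimethylsilane | COc1cc(O[Si](C)(C)C)c(Br)cc1OCc1ccccc1
F8 | step 5 | 4-(benzyloxy)-5-methoxy-2-(trimethylsilyl)phenol | COc1cc(O)c([Si](C)(C)C)cc1OCc1ccccc1
F9 | step 5 | 4-(benzyloxy)-5-methoxy-2-(trimethylsilyl)phenyl trifluoromethanesulfonate | COc1cc(OS(=O)(=O)C(F)(F)F)c([Si](C)(C)C)cc1OCc1ccccc1
F10 | step 5 | 4-(benzyloxy)-5-methoxybenzyne | COC1=CC#CC=C1OCc1ccccc1
F11 | step 5 | (1S,2S)-6-(benzyloxy)-1-[4-(benzyloxy)-3-methoxyphenyl]-7-methoxy-4-oxo-2-{[(triisopropylsilyl)oxy]methyl}-1,2,3,4-tetrahydronaphthalene (regioisomer of 16) | COc1cc([C@H]2c3cc(OC)c(OCc4ccccc4)cc3C(=O)C[C@@H]2CO[Si](C(C)C)(C(C)C)C(C)C)ccc1OCc1ccccc1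
F12 | step 7 | trimethylsilyl enol ether (C3=C4) of 16 | COc1cc([C@H]2c3cc(OCc4ccccc4)c(OC)cc3C(O[Si](C)(C)C)=C[C@@H]2CO[Si](C(C)C)(C(C)C)C(C)C)ccc1OCc1ccccc1
F13 | step 7 | (1S,2R,3R)-7-(benzyloxy)-1-[4-(benzyloxy)-3-methoxyphenyl]-3-(hydroxymethyl)-6-methoxy-4-oxo-2-{[(triisopropylsilyl)oxy]methyl}-1,2,3,4-tetrahydronaphthalene | COc1cc([C@H]2c3cc(OCc4ccccc4)c(OC)cc3C(=O)[C@@H](CO)[C@@H]2CO[Si](C(C)C)(C(C)C)C(C)C)ccc1OCc1ccccc1
F14 | step 9 | 4-methylbenzenesulfonohydrazone of ketone 18 (C=N geometry not defined) | COc1cc([C@H]2c3cc(OCc4ccccc4)c(OC)cc3C(=NNS(=O)(=O)c3ccc(C)cc3)[C@@H](COCc3ccccc3)[C@@H]2CO[Si](C(C)C)(C(C)C)C(C)C)ccc1OCc1ccccc1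
A1 | alternative 1 | all-trans aryltetralin with trimethylsilyl on C5, methoxy on C6, pinacolboronate on C7, tert-butyldimethylsilyloxymethyl on C2, benzyloxymethyl on C3 and a benzyl-protected pendant phenol | COc1cc([C@H]2c3cc(B4OC(C)(C)C(C)(C)O4)c(OC)c([Si](C)(C)C)c3C[C@@H](COCc3ccccc3)[C@@H]2CO[Si](C)(C)C(C)(C)C)ccc1OCc1ccccc1
A2 | alternative 1 | open-chain 1,7-diyne: 3-aryl-4-(tert-butyldimethylsilyloxymethyl)-5-(benzyloxymethyl)-8-(trimethylsilyl)octa-1,7-diyne with the three stereocentres of A1 | COc1cc([C@@H](C#C)[C@@H](CO[Si](C)(C)C(C)(C)C)[C@H](COCc2ccccc2)CC#C[Si](C)(C)C)ccc1OCc1ccccc1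
A3 | alternative 1 | 2-(methoxyethynyl)-4,4,5,5-tetramethyl-1,3,2-dioxaborolane | COC#CB1OC(C)(C)C(C)(C)O1
A4 | alternative 2 | all-trans aryltetralin with tert-butyl ester on C2 and methyl ester on C3, benzyl ethers on C7 and on the pendant phenol | COc1cc([C@H]2c3cc(OCc4ccccc4)c(OC)cc3C[C@@H](C(=O)OC)[C@@H]2C(=O)OC(C)(C)C)ccc1OCc1ccccc1
A5 | alternative 2 | open-chain diester: tert-butyl 3-aryl-3-[2-(3-methoxy-3-oxopropyl)-4-methoxy-5-(benzyloxy)phenyl]propanoate with the C1 stereocentre of A4 | COc1cc([C@H](CC(=O)OC(C)(C)C)c2cc(OCc3ccccc3)c(OC)cc2CCC(=O)OC)ccc1OCc1ccccc1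
A6 | alternative 3 | all-trans aryltetralin with formyl group on C2, benzyloxymethyl arm on C3, benzyl ether on C7 and free pendant phenol | COc1cc([C@H]2c3cc(OCc4ccccc4)c(OC)cc3C[C@@H](COCc3ccccc3)[C@@H]2C=O)ccc1O
A7 | alternative 3 | bis-aryl carbinol with tethered aldehyde: 3-(benzyloxymethyl)-4-{2-[hydroxy(4-hydroxy-3-methoxyphenyl)methyl]-4-(benzyloxy)-5-methoxyphenyl}butanal (carbinol configuration not defined) | COc1cc(C(O)c2cc(OCc3ccccc3)c(OC)cc2C[C@@H](COCc2ccccc2)CC=O)ccc1O
A8 | alternative 3 | pendant-ring para-quinone methide of A7 (alkene geometry not defined) | COC1=CC(=Cc2cc(OCc3ccccc3)c(OC)cc2C[C@@H](COCc2ccccc2)CC=O)C=CC1=O
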